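**Assumption:** chain numbering is used (C1 = CO2H, C3 = peroxy CH, C6 = ketal carbon), so the target is (3S,6R,12E). (2R)-5-Oxooxolane-2-carboxylic acid, the nitrous-acid deamination product of D-glutamic acid, is taken as a catalogue compound.

## Retrosynthetic overview

1. The only ring of the target, the 1,2-dioxane, is closed last: the C3–O bond forms by intramolecular SN2 opening of a (4R)-β-lactone by a C6 hydroperoxy ketal (inversion at C3), and the ketal centre is then set by anomeric equilibration.
2. The keto β-lactone comes from a (3R)-3-hydroxy-6-oxo acid by carboxyl activation (retention).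
3. The hydroxy keto acid comes from the C6–C7 bond: enyne alkyllithium plus the γ-lactone of (R)-3-hydroxyadipic acid.
4. That lactone acid comes from the C2–C3 bond: photochemical Wolff rearrangement of the diazoketone of the bought (R)-lactone acid, whose stereocentre migrates with retention.
5. The enyne chain comes from Sonogashira coupling of (E)-1-iodoundec-1-ene with 5-chloropent-1-yne.

## Route

Step 1
Reactants: 1 undec-1-yne
Product: 3 (E)-1-iodoundec-1-ene, via alkenylzirconocene chloride 2 (not isolated)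
Conditions: Cp2Zr(H)Cl (1.1 equiv), CH2Cl2, rt; then I2, 0 °C
Reagents that add atoms: iodine, II
Why: Schwartz hydrozirconation adds Zr–H syn and anti-Markovnikov, and iodinolysis of the C–Zr bond goes with retention, so only the E vinyl iodide forms.

Step 2
Reactants: 3 (E)-1-iodoundec-1-ene; 4 5-chloropent-1-yne
Product: 5 (6E)-1-chlorohexadec-6-en-4-yne
Conditions: PdCl2(PPh3)2 (2 mol %), CuI (4 mol %), Et3N, THF, rt
Reagents that add atoms: none
Why: Sonogashira coupling of a vinyl iodide at room temperature keeps the E geometry and leaves the primary chloride untouched.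

Step 3
Reactants: 5 (6E)-1-chlorohexadec-6-en-4-yne
Product: 6 (6E)-1-iodohexadec-6-en-4-yne
Conditions: NaI (3 equiv), acetone, reflux, dark
Reagents that add atoms: sodium iodide, [Na+].[I-]
Why: Finkelstein SN2 exchange, driven by precipitation of NaCl, gives the iodide needed for clean lithium–iodine exchange.

Step 4
Reactants: 7 (2R)-5-oxooxolane-2-carboxylic acid
Product: 9 (5R)-5-(2-diazoacetyl)oxolan-2-one, via acid chloride 8 (not isolated)
Conditions: (COCl)2, DMF (cat.), CH2Cl2, 0 °C to rt, evaporate; CH2N2 (3 equiv), Et2O, 0 °C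
Reagents that add atoms: diazomethane, C=[N+]=[N-]
Why: First stage of the Arndt–Eistert homologation; with excess diazomethane as the only base the α-acyloxy stereocentre is not enolised.

Step 5
Reactants: 9 (5R)-5-(2-diazoacetyl)oxolan-2-one
Product: 11 2-[(2R)-5-oxooxolan-2-yl]acetic acid, via ketene 10 (not isolated)
Conditions: hν (365 nm LED), THF–H2O (4:1), 20 °C
Reagents that add atoms: water, O
Why: Photochemical Wolff rearrangement: loss of N2 and 1,2-shift of the stereogenic carbon with retention forms the C2–C3 bond, and water traps the ketene as the acid while the γ-lactone is inert to neutral water.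

Step 6
Reactants: 11 2-[(2R)-5-oxooxolan-2-yl]acetic acid; 6 (6E)-1-iodohexadec-6-en-4-yne
Product: 14 (3R,12E)-3-hydroxy-6-oxodocos-12-en-10-ynoic acid, via sodium carboxylate 12 (not isolated), via alkyllithium 13 (not isolated)
Conditions: 11, NaH (1.0 equiv), THF, 0 °C; 6, t-BuLi (2.1 equiv), Et2O–pentane, −78 °C; combine at −78 °C, 1 h; 1 M HCl
Reagents that add atoms: none
Why: Lithium–iodine exchange is complete at −78 °C, where the 4-alkynyllithium does not cyclise, and organolithium mono-addition to the γ-lactone stops at the lithium lactolate until the quench, while the pre-formed carboxylate is inert and the C3–O bond is untouched, so C3 stays R.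

Step 7
Reactants: 14 (3R,12E)-3-hydroxy-6-oxodocos-12-en-10-ynoic acid
Product: 16 (4R)-4-[(9E)-3-oxononadec-9-en-7-yn-1-yl]oxetan-2-one, via mixed sulfonic anhydride 15 (not isolated)
Conditions: PhSO2Cl (2 equiv), pyridine, 0 to 4 °C, 16 h
Reagents that add atoms: none
Why: Adam β-lactonisation: the carboxyl is activated as the mixed sulfonic anhydride and acylates the free 3-hydroxyl, so the C3–O bond is not broken and the R configuration is retained.

Step 8
Reactants: 16 (4R)-4-[(9E)-3-oxononadec-9-en-7-yn-1-yl]oxetan-2-one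
Product: 19 2-[(3S,6R)-6-[(6E)-hexadec-6-en-4-yn-1-yl]-6-methoxy-1,2-dioxan-3-yl]acetic acid, via hydroperoxy ketal 17 (not isolated), via epimeric dioxane carboxylate 18 (not isolated)
Conditions: urea·H2O2 (4 equiv), Sc(OTf)3 (5 mol %), MeOH–CH2Cl2 (1:2), 0 °C; cold water wash, swap to THF; KOt-Bu (1.0 equiv), 18-crown-6, THF (0.01 M), −40 to 0 °C; then TsOH·H2O (1.2 equiv), MeOH, 0 °C
Reagents that add atoms: urea–hydrogen peroxide, NC(N)=O.OO; methanol, CO
Why: Proposed new method: the ketone is first turned into its gem-methoxy hydroperoxide (a known Sc(OTf)3/urea–H2O2/MeOH reaction), whose anion cannot reach the lactone carbonyl (8-membered transition state) but is held for a 6-exo-tet SN2 attack on C3, the alkyl carbon of the strained β-lactone, so alkyl–oxygen cleavage forms the C3–O bond and the 1,2-dioxane with inversion (3R to 3S) and releases the carboxylate that is the target's acid, the β-lactone acting as a β-leaving group that cannot suffer the E1cB loss of a β-sulfonyloxy ester; acidic methanol then equilibrates the ketal centre through the cyclic peroxycarbenium ion to the anomerically favoured isomer (axial OMe, both carbon substituents equatorial, 6R), so C6 is controlled by C3; the closest known reactions are the SN2 alkyl–oxygen opening of β-lactones by soft anionic nucleophiles with inversion and the intramolecular alkylation of hydroperoxy ketals by sulfonates, and a peroxide nucleophile has not yet been used to open a β-lactone.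

## Compound list

1 | undec-1-yne | CCCCCCCCCC#C | starting material
2 | (E)-undec-1-enylzirconocene chloride | CCCCCCCCC/C=C/[Zr](Cl)(C1C=CC=C1)C1C=CC=C1 | intermediate
3 | (E)-1-iodoundec-1-ene | CCCCCCCCC/C=C/I | intermediate
4 | 5-chloropent-1-yne | C#CCCCCl | starting material
5 | (6E)-1-chlorohexadec-6-en-4-yne | CCCCCCCCC/C=C/C#CCCCCl | intermediate
6 | (6E)-1-iodohexadec-6-en-4-yne | CCCCCCCCC/C=C/C#CCCCI | intermediate
7 | (2R)-5-oxooxolane-2-carboxylic acid | OC(=O)[C@H]1CCC(=O)O1 | starting material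
8 | (2R)-5-oxooxolane-2-carbonyl chloride | ClC(=O)[C@H]1CCC(=O)O1 | intermediate
9 | (5R)-5-(2-diazoacetyl)oxolan-2-one | [N-]=[N+]=CC(=O)[C@H]1CCC(=O)O1 | intermediate
10 | (5R)-5-(2-oxoethenyl)oxolan-2-one (ketene) | O=C=C[C@H]1CCC(=O)O1 | intermediate
11 | 2-[(2R)-5-oxooxolan-2-yl]acetic acid | OC(=O)C[C@H]1CCC(=O)O1 | intermediate
12 | sodium 2-[(2R)-5-oxooxolan-2-yl]acetate | [Na+].[O-]C(=O)C[C@H]1CCC(=O)O1 | intermediate
13 | [(6E)-hexadec-6-en-4-yn-1-yl]lithium | [Li]CCCC#C/C=C/CCCCCCCCC | intermediate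
14 | (3R,12E)-3-hydroxy-6-oxodocos-12-en-10-ynoic acid | CCCCCCCCC/C=C/C#CCCCC(=O)CC[C@@H](O)CC(=O)O | intermediate
15 | benzenesulfonic (3R,12E)-3-hydroxy-6-oxodocos-12-en-10-ynoic anhydride | CCCCCCCCC/C=C/C#CCCCC(=O)CC[C@@H](O)CC(=O)OS(=O)(=O)c1ccccc1 | intermediate
16 | (4R)-4-[(9E)-3-oxononadec-9-en-7-yn-1-yl]oxetan-2-one | CCCCCCCCC/C=C/C#CCCCC(=O)CC[C@@H]1CC(=O)O1 | intermediate
17 | (4R)-4-[(9E)-3-hydroperoxy-3-methoxynonadec-9-en-7-yn-1-yl]oxetan-2-one (both epimers at the ketal carbon) | CCCCCCCCC/C=C/C#CCCCC(OC)(OO)CC[C@@H]1CC(=O)O1 | intermediate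
18 | potassium 2-[(3S)-6-[(6E)-hexadec-6-en-4-yn-1-yl]-6-methoxy-1,2-dioxan-3-yl]acetate (both C6 epimers) | CCCCCCCCC/C=C/C#CCCCC1(OC)CC[C@@H](CC(=O)[O-])OO1.[K+] | intermediate
19 | 2-[(3S,6R)-6-[(6E)-hexadec-6-en-4-yn-1-yl]-6-methoxy-1,2-dioxan-3-yl]acetic acid | CCCCCCCCC/C=C/C#CCCC[C@]1(OC)CC[C@@H](CC(=O)O)OO1 | target

## Step count and risks

Total steps: 8. Longest linear sequence: 6 (steps 1, 2, 3, 6, 7, 8); 5 from the chiral starting material 7.

**Step 8, the new ring closure, is the most likely to fail.** The β-lactone may be methanolysed during hydroperoxy ketal formation, the peroxy anion may attack a second lactone at the carbonyl, or a ketal oxygen may compete through a five-membered transition state. The fallback uses known chemistry, sets out from 14 and returns at 19. TMSCHN2 gives methyl (3R,12E)-3-hydroxy-6-oxodocos-12-en-10-ynoate F1. MsCl/Et3N at −20 °C gives methyl (3R,12E)-3-(methanesulfonyloxy)-6-oxodocos-12-en-10-ynoate F2. Urea·H2O2/Sc(OTf)3/MeOH gives methyl (3R,12E)-6-hydroperoxy-6-methoxy-3-(methanesulfonyloxy)docos-12-en-10-ynoate F3. KOt-Bu/18-crown-6 then closes the ring by the known intramolecular alkylation of a hydroperoxy ketal by a sulfonate (inversion at C3) to the C6-epimeric methyl 2-[(3S)-6-[(6E)-hexadec-6-en-4-yn-1-yl]-6-methoxy-1,2-dioxan-3-yl]acetate F4. TsOH/MeOH equilibrates it to methyl 2-[(3S,6R)-6-[(6E)-hexadec-6-en-4-yn-1-yl]-6-methoxy-1,2-dioxan-3-yl]acetate F5, and LiOH in THF–water at 0 °C gives 19. The price is possible E1cB loss of the β-mesylate.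

**Step 7 is the second risk.** β-Lactonisation of a 3-hydroxy acid with no α-substituent is sluggish, and the γ-keto group can tie up the hydroxyl as a lactol. The fallback gives up the β-lactone, brings in the peroxide intermolecularly and closes the ring at the ketal carbon; it sets out from 14 and returns at 19. The methyl ester F1 is made as above and converted with 4-nitrobenzenesulfonyl chloride/pyridine into methyl (3R,12E)-3-[(4-nitrophenyl)sulfonyloxy]-6-oxodocos-12-en-10-ynoate F6. Displacement with 2-methoxyprop-2-yl hydroperoxide and CsOH in DMF (inversion) gives methyl (3S,12E)-3-[(2-methoxypropan-2-yl)peroxy]-6-oxodocos-12-en-10-ynoate F7. TsOH in MeOH frees methyl (3S,12E)-3-hydroperoxy-6-oxodocos-12-en-10-ynoate F8, which adds to the C6 ketone and is ketalised in the same pot to the methyl ester F5; saponification gives 19.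

**Step 6 is the third risk.** The alkyllithium may add twice, or the carboxylate salt may be too insoluble. The fallback changes the acyl electrophile and the organometal; it sets out from 11 and 5 and returns at 14. MeNH(OMe)·HCl/AlMe3 opens the lactone to the Weinreb amide (3R)-3-hydroxy-6-[methoxy(methyl)amino]-6-oxohexanoic acid F9. After deprotonation of CO2H and OH with t-BuMgCl (2 equiv), the Grignard reagent [(6E)-hexadec-6-en-4-yn-1-yl]magnesium chloride F10, made from chloride 5 and Mg in THF, adds once to the amide and gives 14 on acidic work-up.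

## Further compounds

F1 | step 8 | methyl (3R,12E)-3-hydroxy-6-oxodocos-12-en-10-ynoate | CCCCCCCCC/C=C/C#CCCCC(=O)CC[C@@H](O)CC(=O)OC
F2 | step 8 | methyl (3R,12E)-3-(methanesulfonyloxy)-6-oxodocos-12-en-10-ynoate | CCCCCCCCC/C=C/C#CCCCC(=O)CC[C@@H](OS(C)(=O)=O)CC(=O)OC
F3 | step 8 | methyl (3R,12E)-6-hydroperoxy-6-methoxy-3-(methanesulfonyloxy)docos-12-en-10-ynoate (both C6 epimers) | CCCCCCCCC/C=C/C#CCCCC(OC)(OO)CC[C@@H](OS(C)(=O)=O)CC(=O)OC
F4 | step 8 | methyl 2-[(3S)-6-[(6E)-hexadec-6-en-4-yn-1-yl]-6-methoxy-1,2-dioxan-3-yl]acetate (both C6 epimers) | CCCCCCCCC/C=C/C#CCCCC1(OC)CC[C@@H](CC(=O)OC)OO1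
F5 | step 8 | methyl 2-[(3S,6R)-6-[(6E)-hexadec-6-en-4-yn-1-yl]-6-methoxy-1,2-dioxan-3-yl]acetate | CCCCCCCCC/C=C/C#CCCC[C@]1(OC)CC[C@@H](CC(=O)OC)OO1
F6 | step 7 | methyl (3R,12E)-3-[(4-nitrophenyl)sulfonyloxy]-6-oxodocos-12-en-10-ynoate | CCCCCCCCC/C=C/C#CCCCC(=O)CC[C@@H](OS(=O)(=O)c1ccc(cc1)[N+](=O)[O-])CC(=O)OC
F7 | step 7 | methyl (3S,12E)-3-[(2-methoxypropan-2-yl)peroxy]-6-oxodocos-12-en-10-ynoate | CCCCCCCCC/C=C/C#CCCCC(=O)CC[C@H](OOC(C)(C)OC)CC(=O)OC
F8 | step 7 | methyl (3S,12E)-3-hydroperoxy-6-oxodocos-12-en-10-ynoate | CCCCCCCCC/C=C/C#CCCCC(=O)CC[C@H](OO)CC(=O)OC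
F9 | step 6 | (3R)-3-hydroxy-6-[methoxy(methyl)amino]-6-oxohexanoic acid | CON(C)C(=O)CC[C@@H](O)CC(=O)O
F10 | step 6 | [(6E)-hexadec-6-en-4-yn-1-yl]magnesium chloride | CCCCCCCCC/C=C/C#CCCC[Mg]Cl
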